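I started with the easiest sum these flasks allow: charge times the fraction of solid gone turns each reading into a molar loss.

| flask | solid substrate | partner | remark | time |
|---|---|---|---|---|
| oak | 0.050 M | 0.10 M | run made earlier |  |
| maple | 0.050 M | 0.15 M | run made earlier |  |
| ash | 0.10 M | 0.20 M | run made earlier |  |
| flask | 0.050 M | 0.200 M |  | 5.0 min |

| run | time / min | target / % | solid substrate / % |
|---|---|---|---|
| oak | 0.500 | 0.8 | 98.6 |
| oak | 1.50 | 1.6 | 94.3 |
| oak | 3.00 | 5.1 | 87.4 |
| oak | 4.00 | 9.1 | 84.4 |
| oak | 6.00 | 12.5 | 78.0 |
| maple | 0.500 | 1.2 | 98.9 |
| maple | 0.833 | 1.6 | 98.2 |
| maple | 1.50 | 2.7 | 94.9 |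
| maple | 3.00 | 7.6 | 87.5 |
| maple | 6.00 | 14.8 | 76.8 |
| ash | 0.500 | 0 | 98.7 |
| ash | 0.833 | 0.1 | 98.8 |
| ash | 1.50 | 1.8 | 98.0 |
| ash | 3.00 | 5.0 | 93.4 |
| ash | 6.00 | 6.1 | 89.4 |

(each reading ± 1 percentage point)

- as a solid, counted per litre of solution: solid substrate
- at the start none of the solid substrate is in solution

- red: doubling the solubility of the solid substrate, all else as stated
- violet: doubling the amount of partner, all else as stated
- ochre: doubling the dissolution coefficient of the solid substrate, all else as stated

* how much target there is at 5.0 min, in percent of the solid substrate charged
* the change that raises the amount of target at 5.0 min, in percent of the solid substrate charged most ("none" if none brings more than 2 percentage points) (red / violet / ochre / none)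
* amount of target at 5.0 min, in percent of the solid substrate charged, after ochre

Over 6.00 min the oak run lost solid at 1.83 mM/min, the maple run at 1.93 mM/min, and the ash run, with twice the oak charge, at 1.77 mM/min. I named their mean, 1.84 mM/min, the dissolving allowance, the solid lost per litre and minute.

Counting the solid lost at that allowance as target, I reckoned 18.4% for the flask at 5.0 min. But a molecule that has left the solid stands at a fork: target, or still waiting in solution. The share of lost solid found as target was 56.8% in oak, 63.8% in maple and 57.5% in ash. Their mean, 59.4%, brought my flask to 11.0%.

Oak and ash differ twofold in partner and in solid charge, yet their shares stand at 56.8% and 57.5%, so I expected little from violet. With the share above its complement, I took dissolving as the rate-limiting step, and doubling the allowance by ochre gave me 22.0%. Oak's loss had slowed, from 2.10 mM/min over 3.00 min to 1.83 mM/min, so I chose red, which also raises the level where dissolving stops.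

The forecast said 12.5%, red and 22.5% after ochre, on the words “Dissolution limits the rate”, and my 11.0% stood lower than its figure.

The flask gave 11.8%; red added 11 percentage points, ochre 9.4 points and violet 0.5 points, and ochre reached 21.2%.

    starting material + partner → target (k = 17.0 /M/min)
    2 partner → side product (k = 4.80 /M/min)
    solid substrate ⇌ starting material, rate k3*(cs3 - [starting material]) while solid is left; crystals form when [starting material] > cs3 (solubility = 20.0 mM, k = 0.110 /min)

In the flask the step to side product ran ahead, with 92% of its turnover done by 2.50 min, when 16.6% of the partner was left, while the dissolving had 53% done. Target reached 11.8% by 5.00 min, with 8.32% of the partner left. Over that time the flask lost solid at 1.96 mM/min, against the allowance of 1.84 mM/min. The neighbour flask with 0.013 M of solid substrate lost 1.96 mM/min; allowance and share gave it 42.0%, and it held 45.3% of target.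

The readings were generated by integration on assumed constants; noise was put on by code.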